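The readings are simulated with constants of no real substance, noise included.

The constant we can carry forward comes from the last reading of the zeta run: if substrate turns into target by a first-order step, with no return, 12.6% of target at 15.0 min gives the turnover half-time, the time in which substrate falls by half, of 1.29 h, with no concentration in it.

| flask | substrate | temperature | remark | time |
|---|---|---|---|---|
| zeta | 34 mM | 20 °C | run made earlier |  |
| ochre | 23 mM | 20 °C |  | 2.5 h |
| blue | 23 mM | 5 °C |  | 2.5 h |
| amber | 23 mM | 35 °C |  | 2.5 h |
| grey | 23 mM | 50 °C |  | 2.5 h |

zeta run (percent of the substrate charged)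

| time / min | target / % |
|---|---|
| 1.33 | 1.3 |
| 2.00 | 2.5 |
| 3.00 | 3.0 |
| 5.00 | 5.0 |
| 10.0 | 9.0 |
| 15.0 | 12.6 |

(readings scatter by 0.3 percentage points)

- the earlier runs do not show what temperature does; that part of a forecast is a guess

1. which flask leads in amount of target, in percent of the substrate charged ("all alike" within 1.5 percentage points) (ochre / blue / amber / grey / all alike)
2. how much target is there at the end, in percent of the substrate charged: ochre
3. how much target is there at the end, in percent of the substrate charged: blue
4. how much target is there at the end, in percent of the substrate charged: amber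
5. how much target is there at the end, in percent of the substrate charged: grey

Ochre stands at the temperature of the zeta run and lasts 2.5 h, so we reckon that substrate falls to 26.0% and target reaches 74.0%, while for blue, amber and grey the earlier runs show nothing of temperature and we commit to no number.

The forecast gave 62% for ochre, less than our 74.0%, 26% for blue, 87% for amber and 93% for grey, and said: “Grey is the likely leader, narrowly over amber.”

The flask that leads is ochre, with 50.5% of target, against 45.0% in amber, 26.4% in grey and 13.6% in blue.

    substrate ⇌ target (K = 1.80, k = 0.590 h⁻¹, Ea = 101 kJ mol⁻¹, ΔH = −10.0 kJ mol⁻¹)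
    target ⇌ isomer of the product A (K = 0.0810, k = 0.0310 h⁻¹, Ea = 96.0 kJ mol⁻¹, ΔH = −17.0 kJ mol⁻¹)
    isomer of the product A ⇌ isomer of the product B (K = 0.430, k = 0.170 h⁻¹, Ea = 85.0 kJ mol⁻¹, ΔH = 31.0 kJ mol⁻¹)
    isomer of the product B ⇌ substrate (k = 0.130 h⁻¹, Ea = 85.0 kJ mol⁻¹)
    2 substrate → homo dimer (k = 2.90 M⁻¹ h⁻¹, Ea = 73.0 kJ mol⁻¹)
    (constants at 20 °C)

In ochre, substrate stands at 49.8% after 1.25 h, where our half-time of 1.29 h reckons 51.1%, but at 35.3% after 2.50 h, higher than the 26.0% we reckoned. The relaxation half-life of substrate and target in ochre by their step alone, both ways together, is 0.755 h, shorter than the 2.5 h of the run, whereas the half-life of target by the forward rate of its turning into isomer of the product A alone, taken at 0.599 h, is 22 h, longer than the run. Having no concentration in it, our 1.29 h reckons the same 26.0% of substrate for the neighbour of ochre charged with 57 mM of substrate, which ends with 29.4% of substrate, 44.8% of target and 23.3% of homo dimer.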